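A direct plan would close ring A last: 2,3,5-tribromothiophene A1 would be oxidised to 2,3,5-tribromothiophene 1,1-dioxide A2 while 2,4-dibromophenol would be alkylated to methyl 2-(2,4-dibromophenoxy)acetate A3 and then silylated to 1-methoxy-1-(trimethylsilyloxy)-2-(2,4-dibromophenoxy)ethene A4 as a silyl ketene acetal; A2 and A4 would then combine in an inverse-demand [4+2] cycloaddition followed by loss of SO2, ketal hydrolysis and tautomerisation.
Its weakest points would be:
- the oxidation of the electron-poor thiophene A1, which would need concentrated H2O2 with trifluoroacetic anhydride and would give a dioxide prone to decomposition;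
- the ring-forming cycloaddition, whose orientation would rest on a small bias between two brominated diene termini, the reverse orientation placing the bromines at C3, C5 and C6;
- the position of this three-event cascade as the last step, run on all the material with a crude, moisture-sensitive acetal, after two steps spent on a two-carbon unit.

**Plan of the new route**
The retrosynthesis would cut C4–Br and C6–Br first, then dearomatise ring A to a cyclohex-2-enone, turn C3–Br back into a carbonyl, and last cut the C2–O ether bond to a carbene at C2 of cyclohexane-1,3-dione and 2,4-dibromophenol.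
The enabling feature: in ring A the ether carbon C2 lies between C1 (OH) and C3 (Br), which map onto the two equivalent carbonyls of the mirror-symmetric dione, and C4 and C6 are para and ortho to the hydroxyl, where a phenol brominates anyway.
Both six-membered rings would be bought: ring A is present as a saturated carbocycle from step 1, ring B is attached to it in step 2, and ring A turns aromatic only in step 4.
No ring is closed, so no cycloaddition orientation, no thiophene oxidation and no ketene acetal arise, and the last step is a plain bromination.

Key step: step 2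

Remark: compound 6 is a 2-substituted cyclohexane-1,3-dione and is written as its enol, the tautomer expected to predominate; the target has no stereocentre.

Step 1
Reactants: 1 cyclohexane-1,3-dione
Product: 2 2-diazocyclohexane-1,3-dione
Conditions: 4-AcNHC6H4SO2N3, Et3N, MeCN, 0 °C → rt
Reagents that add atoms: 4-acetamidobenzenesulfonyl azide, CC(=O)Nc1ccc(cc1)S(=O)(=O)N=[N+]=[N-]
Why: Regitz diazo transfer, in which the amine deprotonates the doubly activated C2 methylene (pKa near 5), the enolate attacks the terminal azide nitrogen and the triazene fragments to the acceptor/acceptor diazo compound and the sulfonamide, no other position of 1 being acidic enough to react.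

Step 2
Reactants: 2 2-diazocyclohexane-1,3-dione; 3 2,4-dibromophenol
Product: 6 2-(2,4-dibromophenoxy)-3-hydroxycyclohex-2-en-1-one, via dirhodium carbene 4 (not isolated), via oxonium ylide 5 (not isolated)
Conditions: Rh2(OAc)4 (1 mol %), PhF, 70 °C, slow addition of 2 to 3 (1.5 equiv)
Reagents that add atoms: none
Why: Dirhodium tetraacetate, a divalent rhodium carboxylate, should take N2 from 2 to give the electrophilic acceptor/acceptor carbene 4, which the phenol oxygen of 3 attacks to form oxonium ylide 5, and proton transfer from oxygen to the enolate then gives 6 as its hydrogen-bonded enol. The closest known reaction type is the rhodium-catalysed O–H insertion of 2-diazo-1,3-dicarbonyl compounds into alcohols and phenols. No ring is closed and no stereocentre is formed, since C2 of 6 is sp2 in the enol and 6 is achiral. The step needs O–H capture to beat attack of the carbene on an aromatic ring, Wolff ring contraction, carbene dimerisation and insertion into the enol O–H of 6; the acidic hydroxyl of 3 (pKa near 8) is the best nucleophile present, ring B is deactivated by two bromines, and slow addition of 2 to an excess of 3 keeps the carbene concentration low. Site selectivity is not in question, because C2 is the only diazo carbon and the mirror plane of the dione places the new ether oxygen between the two carbonyls that later become C1–OH and C3–Br. The aryl C–Br bonds should be untouched, because divalent rhodium carboxylates do not insert into them, which copper- or palladium-mediated aryl ether couplings could not promise here.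

Step 3
Reactants: 6 2-(2,4-dibromophenoxy)-3-hydroxycyclohex-2-en-1-one
Product: 8 3-bromo-2-(2,4-dibromophenoxy)cyclohex-2-en-1-one, via enoxyphosphonium bromide 7 (not isolated)
Conditions: Ph3PBr2, Et3N, MeCN, 0 °C → rt
Reagents that add atoms: triphenylphosphine dibromide, Br[P+](c1ccccc1)(c1ccccc1)c1ccccc1.[Br-]
Why: Deoxybromination of a vinylogous acid to a β-bromo enone, in which the enolate oxygen attacks phosphorus to give 7 and bromide then adds at C3 and expels Ph3P=O by addition–elimination; the mirror plane of 6 makes both carbonyls equivalent so only one bromo enone can form, and the aryl ether and aryl bromides are inert.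

Step 4
Reactants: 8 3-bromo-2-(2,4-dibromophenoxy)cyclohex-2-en-1-one
Product: 11 3-bromo-2-(2,4-dibromophenoxy)phenol, via 6-bromo enone 9 (not isolated), via cross-conjugated dienone 10 (not isolated)
Conditions: CuBr2 (2.2 equiv), LiBr, MeCN, reflux
Reagents that add atoms: none
Why: Copper dibromide aromatisation of a cyclohex-2-enone, in which divalent copper brominates the cross-conjugated enol at C6 to give 9, bromide-assisted loss of HBr gives dienone 10 and this tautomerises irreversibly to the phenol; bromination at C4 through the extended dienol would end in the same phenol, the sp2-bound C3–Br cannot be eliminated, the two bromines on ring B should keep it from acid-promoted cyclodehydration onto the C1 carbonyl, and any bromination of 11 at C4 by excess CuBr2 would only anticipate step 5.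

Step 5
Reactants: 11 3-bromo-2-(2,4-dibromophenoxy)phenol
Product: 13 3,4,6-tribromo-2-(2,4-dibromophenoxy)phenol, via 4-bromo phenol 12 (not isolated)
Conditions: Br2 (2.05 equiv), AcOH, 15 °C → rt
Reagents that add atoms: bromine, BrBr
Why: Electrophilic aromatic bromination under control of the free hydroxyl, the strongest donor on ring A, so that C4 (para to OH) should react first to give 12 and C6 (ortho to OH) second, whereas C5 is meta to OH and activated only by the electron-poor aryloxy oxygen and the one free ortho position of ring B lies on a ring deactivated by two bromines.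

**Compound list**
1 | cyclohexane-1,3-dione | O=C1CCCC(=O)C1 | starting material
2 | 2-diazocyclohexane-1,3-dione | [N-]=[N+]=C1C(=O)CCCC1=O | intermediate
3 | 2,4-dibromophenol | Oc1ccc(Br)cc1Br | starting material
4 | (2,6-dioxocyclohexylidene)dirhodium tetraacetate, the metal carbene (SMILES shows the carbene carbon on one rhodium; acetates and second rhodium omitted) | O=C1CCCC(=O)C1=[Rh] | intermediate
5 | oxonium ylide from carbene 4 and phenol 3 (zwitterion) | O=C1CCCC([O-])=C1[OH+]c1ccc(Br)cc1Br | intermediate
6 | 2-(2,4-dibromophenoxy)-3-hydroxycyclohex-2-en-1-one (enol of 2-(2,4-dibromophenoxy)cyclohexane-1,3-dione) | O=C1CCCC(O)=C1Oc1ccc(Br)cc1Br | intermediate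
7 | [2-(2,4-dibromophenoxy)-3-oxocyclohex-1-en-1-yl]oxytriphenylphosphonium bromide | O=C1CCCC(O[P+](c2ccccc2)(c2ccccc2)c2ccccc2)=C1Oc1ccc(Br)cc1Br.[Br-] | intermediate
8 | 3-bromo-2-(2,4-dibromophenoxy)cyclohex-2-en-1-one | O=C1CCCC(Br)=C1Oc1ccc(Br)cc1Br | intermediate
9 | 3,6-dibromo-2-(2,4-dibromophenoxy)cyclohex-2-en-1-one (racemic) | O=C1C(Br)CCC(Br)=C1Oc1ccc(Br)cc1Br | intermediate
10 | 3-bromo-2-(2,4-dibromophenoxy)cyclohexa-2,5-dien-1-one | O=C1C=CCC(Br)=C1Oc1ccc(Br)cc1Br | intermediate
11 | 3-bromo-2-(2,4-dibromophenoxy)phenol | Oc1cccc(Br)c1Oc1ccc(Br)cc1Br | intermediate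
12 | 3,4-dibromo-2-(2,4-dibromophenoxy)phenol | Oc1ccc(Br)c(Br)c1Oc1ccc(Br)cc1Br | intermediate
13 | 3,4,6-tribromo-2-(2,4-dibromophenoxy)phenol | Oc1c(Br)cc(Br)c(Br)c1Oc1ccc(Br)cc1Br | target

**Step count**
Total steps: 5. Longest linear sequence: 5 steps (1 → 13); 3 enters at step 2.

**Steps most likely to fail**

1. Step 4. The aromatisation could stall at the brominated ketone, or the HBr formed could degrade the bromo enone before HBr loss and tautomerisation are complete. The fallback sets out from 3 and returns at 11, taking the substitution pattern of ring A from an aromatic aldehyde instead. Nucleophilic aromatic substitution of the fluoride of commercial 3-bromo-2-fluorobenzaldehyde by 3, activated by the ortho formyl group (K2CO3, DMF, 110 °C), would give 3-bromo-2-(2,4-dibromophenoxy)benzaldehyde F1 as the diaryl ether. Baeyer–Villiger oxidation of F1 with 3-chloroperbenzoic acid (mCPBA) in CH2Cl2 would give 3-bromo-2-(2,4-dibromophenoxy)phenyl formate F2 by aryl migration. Methanolysis of F2 in MeOH containing a catalytic amount of HCl would give 11.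

2. Step 2. The carbene could be diverted into ring contraction, attack on an arene or dimerisation if capture by the hindered ortho-bromo phenol is slow. The fallback sets out from 3 and returns at 6, closing ring A by Claisen condensation instead. Alkylation of 3 with ethyl 4-chloroacetoacetate (NaH, 2 equiv, THF) would give ethyl 4-(2,4-dibromophenoxy)-3-oxobutanoate F3 after work-up. Michael addition of F3 to ethyl acrylate (NaOEt, EtOH) would give racemic diethyl 2-[(2,4-dibromophenoxy)acetyl]pentanedioate F4 in the first stage. In the same flask the aryloxy-bearing carbon of F4 would condense onto the distal ester to give racemic ethyl 3-(2,4-dibromophenoxy)-2,4-dioxocyclohexane-1-carboxylate F5 as a keto–enol mixture. Hydrolysis and decarboxylation of F5 in aqueous HCl and AcOH at 90 °C would give 6.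

3. Step 5. Bromination could run on to C5 of ring A or to the free ortho position of ring B, or proceed unevenly at C4 and C6. The fallback sets out from 8 and returns at 13, setting the C6 bromine before aromatisation. Phenyltrimethylammonium tribromide (2 equiv, THF) would brominate 8 twice at C6, by way of 9, to give 3,6,6-tribromo-2-(2,4-dibromophenoxy)cyclohex-2-en-1-one F6 as the geminal dibromide. Heating F6 with Li2CO3 in DMF at 100 °C would eliminate HBr to give 3,6-dibromo-2-(2,4-dibromophenoxy)cyclohexa-2,5-dien-1-one F7 and this would tautomerise in the same flask to 3,6-dibromo-2-(2,4-dibromophenoxy)phenol F8 as the aromatic product. One equivalent of Br2 in AcOH could then enter F8 only para to the hydroxyl, giving 13.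

**Further compounds**
F1 | step 4 | 3-bromo-2-(2,4-dibromophenoxy)benzaldehyde | O=Cc1cccc(Br)c1Oc1ccc(Br)cc1Br
F2 | step 4 | 3-bromo-2-(2,4-dibromophenoxy)phenyl formate | O=COc1cccc(Br)c1Oc1ccc(Br)cc1Br
F3 | step 2 | ethyl 4-(2,4-dibromophenoxy)-3-oxobutanoate | CCOC(=O)CC(=O)COc1ccc(Br)cc1Br
F4 | step 2 | diethyl 2-[(2,4-dibromophenoxy)acetyl]pentanedioate | CCOC(=O)CCC(C(=O)OCC)C(=O)COc1ccc(Br)cc1Br
F5 | step 2 | ethyl 3-(2,4-dibromophenoxy)-2,4-dioxocyclohexane-1-carboxylate | CCOC(=O)C1CCC(=O)C(Oc2ccc(Br)cc2Br)C1=O
F6 | step 5 | 3,6,6-tribromo-2-(2,4-dibromophenoxy)cyclohex-2-en-1-one | O=C1C(Br)(Br)CCC(Br)=C1Oc1ccc(Br)cc1Br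
F7 | step 5 | 3,6-dibromo-2-(2,4-dibromophenoxy)cyclohexa-2,5-dien-1-one | O=C1C(Br)=CCC(Br)=C1Oc1ccc(Br)cc1Br
F8 | step 5 | 3,6-dibromo-2-(2,4-dibromophenoxy)phenol | Oc1c(Br)ccc(Br)c1Oc1ccc(Br)cc1Br
A1 | direct plan | 2,3,5-tribromothiophene | Brc1cc(Br)c(Br)s1
A2 | direct plan | 2,3,5-tribromothiophene 1,1-dioxide | O=S1(=O)C(Br)=C(Br)C=C1Br
A3 | direct plan | methyl 2-(2,4-dibromophenoxy)acetate | COC(=O)COc1ccc(Br)cc1Br
A4 | direct plan | 1-methoxy-1-(trimethylsilyloxy)-2-(2,4-dibromophenoxy)ethene | COC(O[Si](C)(C)C)=COc1ccc(Br)cc1Br
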